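## Analysis of the target

The target is a drimane-type bicyclic sesquiterpenoid ester. In drimane numbering, ring A (C1–C5, C10) is saturated and carries the gem-dimethyl group at C4 and the angular methyl at C10. Ring B (C5–C10) carries a C7=C8 double bond conjugated with the C12 aldehyde on C8, a tertiary carbinol at C9 bearing the C11 carboxylic acid, and at C6 a (2E,4E,6E)-octa-2,4,6-trienoate. The four stereocenters C5, C6, C9 and C10 are contiguous: the SMILES places the C10 methyl and C5–H cis (a cis-fused decalin) and puts the C6 acyloxy group and the C9 hydroxyl on that same face (β below), so the C9 carboxyl is α. Sensitive groups are the trienoate, the allylic ester, the enal and the γ-oxo-acid pair C11/C12, which can close to a 12-hydroxy-11,12-olide. The difficulty lies in three adjacent fully substituted carbons (C4, C10, C9) around a cis junction, a tertiary alcohol syn to the angular methyl, and two neighbouring one-carbon groups at different oxidation levels. The plan rests on the cis C5/C10 junction flanked by C4 and by C9/C8 with their carbonyl carbons: C10 and C7 become bridgeheads of a bicyclo[2.2.2]octene whose C8–C9 bridge is a butenolide, whose C5=C6 bridge is the alkene and whose C1–C2 bridge is the oxygenated remnant of a dearomatised arene, and a [3,3] shift forming C4–C5 turns the cage into the decalin.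

## Retrosynthetic reasoning

**29 ⇒ 28 ⇒ 27.** No C–C bond is cut. The open oxo-acid 29 is the ring-chain tautomer of lactol 28, which comes from the menthyl lactone acetal 27 by cleaving only the C12–O(menthyl) bond. Keeping C11 and C12 tied as one lactone acetal until the end means that the enal, the acid and the trienoate never meet basic reagents.

**27 ⇒ 24 + 25.** The C6–O acyl bond is cut. The triene is the most fragile part, so it enters last but one. The forward reaction must acylate the secondary allylic 6-OH and leave the tertiary 9-OH.

**24 ⇒ 22.** The C9–O bond is cut. In 22, C9–H is α to the lactone carbonyl and allylic, so a dienolate forms easily. This is done only after C8 has become trigonal: while the lactone is cis-fused at a saturated C8 (compounds 13–21), an electrophile would enter on the face of H-9 and give the wrong C9 epimer. With C7=C8 in place, the face is chosen by the C12 menthyloxy group and the C10 substituents, and C11 can swing to the α-face.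

**22 ⇒ 19 ⇒ 18.** The C6–O bond is cut and the alkene is moved back to C6=C7. Epoxidation and selenium-mediated transposition deliver oxygen at C6 and the alkene at C7=C8 in an antarafacial sense. This is what the structure needs, because the oxygen must be β while the hydrogen to be lost at C8 is α.

**18 ⇒ 14 ⇒ 13.** The ring A oxygens at C1 and C2 are relics of the rearrangement and are removed reductively. Nothing else in the molecule is changed.

**13 ⇒ 10 (key disconnection).** The C4–C5 bond is cut and C2–C7 is reconnected. This takes the cis-decalin back to the bicyclo[2.2.2]octenol 10 and removes ring A, the quaternary C4 and the C5 stereocenter in one move. C10 is already quaternary as a bridgehead, and C8, C9 and C12 are already set. The forward anionic oxy-Cope rearrangement has to form a bond to a fully substituted alkene terminus.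

**10 ⇒ 7 + 8.** The bond between the carbinol carbon and the alkenyl group is cut. The alkenyl-metal reagent from 8 must add to ketone 7 from the side of the alkene bridge so that the two ends of the 1,5-diene face each other.

**7 ⇒ 6 ⇒ 5 ⇒ 4.** This is an exchange of oxygen functions (ketone reduced and O-methylated, ketal hydrolysed). It is needed because the cycloaddition places the ketone next to the methylated bridgehead, whereas the rearrangement needs the carbinol next to the unsubstituted one. The single methoxy group that remains at C3 is turned away from the alkenyl side, which relieves the crowded transition state of the key step.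

**4 ⇒ 3 + 2; 3 ⇒ 1.** The two σ-bonds of the cage are cut (Diels–Alder), then the dienone 3 is traced to phenol 1 by oxidative dearomatisation. The lactone carbonyl carbon (future C11) must end on the carbon attached to the methylated bridgehead. A butenolide bonds through its electrophilic β-carbon to the dienone terminus remote from the carbonyl. The methyl group is therefore placed on the terminus next to the carbonyl, that is, ortho to the hydroxyl in 1, so that electronic and steric preferences point the same way. With the methyl on the remote terminus, the intrinsic polarisation of the dienone would work against the required orientation. The acetal carbon of 2 is the only purchased stereocenter and controls all others.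

## Alternatives that were turned down

**Alternative 1:** Ring A would be cut at C1–C10 and C4–C5 and made by an intermolecular Diels–Alder reaction of quinone A1 with diene A2 under a chiral cationic boron Lewis acid, giving the cis-fused enedione A3.
- For it: two cheap achiral partners, a catalytic source of chirality, and one step that sets the quaternary C10, the cis junction and the gem-dimethyl carbon, with oxygen already at C6 and C9 and C12 present as a methyl group. On brevity up to the decalin, and on avoiding a stoichiometric auxiliary, it is stronger than the chosen route.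
- Against it: A2 carries a methyl group cis on its reacting terminus, so its s-cis conformer is strained; such dienes cycloadd sluggishly and tend to ionise or polymerise under strong Lewis acids. In A3 the junction hydrogen at C5 is α to the C6 ketone, so the cis fusion can be lost by enolisation. C11 must still be attached to the C9 ketone beside the quaternary C10 with the tertiary alcohol on the right face. The C12 methyl must be oxidised, the two ketones told apart, and the ring A alkene reduced beside an enone.
- Comparison: the chosen strategy brings C11 and C12 together at their final oxidation levels in one lactone acetal, forms the cis junction by a stereospecific shift and never places C5 next to a carbonyl group.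

**Alternative 2:** Both rings would be cut at once, at C5–C10 and C8–C9, leading to the acyclic trienal A4, whose intramolecular Diels–Alder reaction under a chiral boron Lewis acid would give the bicyclic aldehyde A5.
- For it: ring A, ring B and three stereocenters arise in one catalytic step; C6 is already oxygenated as a silyl enol ether and both C11 and C12 are in place. In making the whole decalin in one step it equals the chosen route.
- Against it: A4 needs a long linear synthesis with three controlled alkene geometries, among them a Z-trisubstituted enal and a Z silyl dienol ether. The C5–C10 bond joins a diene terminus next to the quaternary C4 to a fully substituted dienophile carbon. The Lewis acid may divert the silyl dienol ether into a stepwise Mukaiyama–Michael path, which forfeits the stereospecificity on which the cis junction depends. After cyclisation C12 is at the alcohol level, C11 at the aldehyde level, C9 has no oxygen and the alkene is at C6=C7, so the later redox work is no shorter.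
- Comparison: the chosen route forms its congested C4–C5 bond inside a rigid cage reached in five steps from an arene, with the geometry fixed by the cage and not by a catalyst.

**Alternative 3:** Ring B would be cut at C8–C9 and C7–C8 and traced to the cis-hydrindanone A6. Lewis-acid-promoted addition of the diazo ester A7 to its C9 ketone and 1,2-shift of C7 would expand the five-membered ring to the β-keto ester A8.
- For it: the absolute configuration comes from a well-tried amino-acid-catalysed annulation, the C6 oxygen is set early, and after expansion C9 is a ketone and C12 sits on C8, ready for the C7=C8 alkene. On early, precedented control of C5, C6 and C10 it is at least as strong as the chosen route.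
- Against it: A6, with its gem-dimethyl group and cis junction, is itself a multistep target. The ketone is neopentyl, so addition of A7 is slow and migration of C7 in preference to C10 is not assured. C11 must then be added to the hindered C9 ketone with facial control. C12 arrives at the acid level while C11 is absent, the reverse of what the target needs, which costs reduction and protection steps.
- Comparison: the chosen strategy delivers both carbons in one cycloaddition, differentiated from the start.

Key step: step 6

Conventions: decalins carry drimane numbering (C11 on C9, C12 on C8); β is the face of the C10 methyl, and "cis-fused" means 5β-H. Compounds 4–11 are numbered as bicyclo[2.2.2]oct-5-enes with C1 the unsubstituted bridgehead, C4 the methylated bridgehead, C7 on C1 and C8 on C4. d-Menthyl is (1S,2R,5S)-2-isopropyl-5-methylcyclohexyl.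

Assumption: the 12-hydroxy-11,12-olide 28 and the open 12-oxo-11-oic acid 29 are ring-chain tautomers that interconvert by proton transfer; the target is taken as the open form as drawn.

## Route

Step 1
Reactants: 1 2-methoxy-6-methylphenol; 2 (5S)-5-[(1S,2R,5S)-menthyloxy]furan-2(5H)-one
Product: 4 endo adduct (lactone-fused 2,2-dimethoxy-4-methylbicyclo[2.2.2]oct-5-en-3-one d-menthyl acetal; lactone C=O carbon on C8), via masked o-benzoquinone 3 (not isolated)
Conditions: 1 (1.5 equiv), PhI(OAc)2, MeOH, 0 °C; evaporate; then 2, toluene, 100 °C
Reagents that add atoms: methanol, CO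
Why: PhI(OAc)2 oxidises the phenol to a phenoxonium ion that methanol traps at the methoxy-bearing ortho carbon, giving the masked o-benzoquinone 3, whose 2-methyl group slows self-dimerisation; the Diels–Alder reaction with 2 should be endo (lactone syn to the new C5=C6 bridge) and anti to the menthyloxy group, which sets C1, C4, C7 and C8 from the acetal carbon. Regiochemistry follows the polarisation of both partners: the electrophilic β-carbon of the butenolide bonds to C5 of the dienone, the unsubstituted terminus remote from the carbonyl, so the carbon bearing the lactone carbonyl ends on the methylated bridgehead.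

Step 2
Reactants: 4 endo adduct
Product: 5 lactone-fused 2,2-dimethoxy-4-methylbicyclo[2.2.2]oct-5-en-3-ol d-menthyl acetal (3-OH syn to the C7–C8 bridge)
Conditions: NaBH4, MeOH–CH2Cl2, −20 → 0 °C
Reagents that add atoms: none
Why: Chemoselective borohydride reduction of the α,α-dimethoxy ketone, which is activated by the adjacent ketal while the lactone acetal survives at low temperature; hydride should enter from the open side of the C5=C6 bridge, away from the inward hydrogens of the C7–C8 bridge. The new center is a spectator that is deleted in step 7.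

Step 3
Reactants: 5 alcohol
Product: 6 lactone-fused 2,2,3-trimethoxy-4-methylbicyclo[2.2.2]oct-5-ene d-menthyl acetal
Conditions: MeOTf, 2,6-di-tert-butyl-4-methylpyridine, CH2Cl2, 0 → 35 °C
Reagents that add atoms: methyl trifluoromethanesulfonate, COS(=O)(=O)C(F)(F)F
Why: O-Methylation under non-basic conditions avoids enolising the lactone; the methyl ether carries the C3 oxygen through the Grignard and KH steps, blocks α-ketol rearrangement after ketal hydrolysis and later serves as the leaving group for SmI2.

Step 4
Reactants: 6 trimethoxy compound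
Product: 7 lactone-fused 3-methoxy-4-methylbicyclo[2.2.2]oct-5-en-2-one d-menthyl acetal
Conditions: TsOH·H2O (cat.), acetone–H2O, 40 °C
Reagents that add atoms: water, O
Why: Acid-catalysed hydrolysis of the dimethyl ketal unveils the ketone next to the unsubstituted bridgehead and completes the 1,2-carbonyl transposition begun in steps 2 and 3. The lactone acetal is an acylal whose oxocarbenium ion is destabilised by the acyloxy oxygen, so mild aqueous acid should discriminate.

Step 5
Reactants: 7 methoxy ketone; 8 2-methylprop-1-enylmagnesium bromide
Product: 10 lactone-fused 3-methoxy-4-methyl-2-(2-methylprop-1-enyl)bicyclo[2.2.2]oct-5-en-2-ol d-menthyl acetal (alkenyl group syn to C5=C6), via organocerium reagent 9 (not isolated)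
Conditions: CeCl3, THF, −78 °C; then 7, −78 → −40 °C; aq. NH4Cl
Reagents that add atoms: none
Why: CeCl3-mediated Grignard 1,2-addition (organocerium reagent), which suppresses enolisation of the α-methoxy ketone and leaves the lactone untouched at low temperature. Attack from the C5=C6 side is also anti to the 3-methoxy group, so the alkenyl group should end syn to the alkene bridge, as the rearrangement requires; the carbinol center is set by the bicyclic framework.

Step 6
Reactants: 10 alkenyl carbinol
Product: 13 cis-fused 1α-methoxy-2-oxodrim-6-en-11,12-olide 12-(d-menthyl) acetal, via potassium alkoxide 11 (not isolated), via potassium enolate 12 (not isolated)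
Conditions: KH, 18-crown-6, THF, 0 → 60 °C; AcOH, −78 °C
Reagents that add atoms: none
Why: KH with 18-crown-6 gives the free potassium alkoxide 11, whose oxyanion weakens the adjacent C2–C1 bond and triggers a concerted [3,3]-sigmatropic shift of the 1,5-diene CMe2=CH–C2(O−)–C1–C6=C5 (bicyclic numbering): the CMe2 terminus bonds to C5 while C2–C1 breaks, giving enolate 12 and, after protonation, ketone 13. The closest known reaction type is the anionic oxy-Cope rearrangement of 2-alkenylbicyclo[2.2.2]oct-5-en-2-ols derived from masked o-benzoquinones, an established route to cis-decalins. Ring A, a six-membered carbocycle, is closed by the new C4–C5 σ-bond (drimane numbering) within a six-centre boat transition state; a chair is excluded because it would drive the alkenyl CH into the C3 bridge. The one new stereocenter, C5, is fixed by the cage: the alkenyl group can reach the alkene only on the face turned towards the C2–C3 bridge, so C4 arrives cis to C1 on C10 and C5–H comes out cis to the C10 methyl; C8, C9, C10 and the acetal carbon pass through unchanged. The step needs the [3,3] shift to win over alkoxide fragmentation, a [1,3] shift and lactone enolisation; the syn alkenyl group from step 5, the rigid cisoid 1,5-diene and the use of base only on the most acidic O–H should secure this. The Z-methyl of the CMe2 terminus is pressed towards the bridgehead methyl in the transition state, which makes this case slower than a vinyl one and is the reason C3 carries only one methoxy group, turned away from the alkenyl side. A cold AcOH quench keeps enolate 12 from reacting with the lactone.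

Step 7
Reactants: 13 α-methoxy ketone
Product: 14 cis-fused 2-oxodrim-6-en-11,12-olide 12-(d-menthyl) acetal
Conditions: SmI2, THF–MeOH, −78 °C
Reagents that add atoms: none
Why: Reductive cleavage of an α-alkoxy ketone: SmI2 forms the ketyl, a second electron transfer expels methoxide and methanol protonates the samarium enolate. The isolated alkene, the lactone and the acetal are inert under these conditions and no stereocenter of the target is touched.

Step 8
Reactants: 14 ketone
Product: 15 2-(p-toluenesulfonylhydrazone) of 14 (mixture of C=N isomers)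
Conditions: TsNHNH2, EtOH, 60 °C
Reagents that add atoms: p-toluenesulfonyl hydrazide, Cc1ccc(cc1)S(=O)(=O)NN
Why: Condensation of the cyclohexanone, flanked by two methylene groups, with tosylhydrazide prepares a mild Wolff–Kishner-type deoxygenation; neutral ethanol does not affect the acetal or the lactone.

Step 9
Reactants: 15 tosylhydrazone
Product: 18 cis-fused drim-6-en-11,12-olide 12-(d-menthyl) acetal, via N-boryl hydrazine 16 (not isolated), via diazene 17 (not isolated)
Conditions: catecholborane, CHCl3, 0 °C → rt; then NaOAc·3H2O, 60 °C
Reagents that add atoms: none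
Why: Kabalka variant of the Caglioti reduction: catecholborane adds hydride to C=N, acetate-induced loss of p-toluenesulfinate gives the diazene, and loss of N2 leaves CH2 at C2. The lactone, the acetal and the disubstituted alkene should survive, since uncatalysed hydroboration by catecholborane is slow at this temperature.

Step 10
Reactants: 18 alkene
Product: 19 cis-fused 6β,7β-epoxydriman-11,12-olide 12-(d-menthyl) acetal
Conditions: mCPBA, NaHCO3, CH2Cl2, 0 °C
Reagents that add atoms: 3-chloroperoxybenzoic acid, OOC(=O)c1cccc(Cl)c1
Why: Prilezhaev epoxidation of the only alkene. Attack is expected on the β-face, because the α-face of ring B is covered by ring A (the axial C1 methylene on C10), while the β-face carries only the flat lactone with its menthyloxy group pointing away; the margin is modest. The epoxide oxygen becomes the C6 oxygen of the target.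

Step 11
Reactants: 19 epoxide
Product: 22 cis-fused 6β-hydroxydrim-7-en-11,12-olide 12-(d-menthyl) acetal, via hydroxy selenide 20 (not isolated), via selenoxide 21 (not isolated)
Conditions: (PhSe)2, NaBH4, EtOH, rt → 50 °C; then H2O2, pyridine, THF, 0 °C → rt
Reagents that add atoms: none
Why: Sharpless epoxide-to-allylic-alcohol transposition: the selenolate opens the epoxide by SN2 attack at C7 from the α-face (C6 is shielded by the neopentyl C5/C4 junction), giving 6β-OH/7α-SePh. Oxidation to the selenoxide is followed by syn-elimination with the cis (α) hydrogen at C8, away from the carbinol carbon, which places the alkene at C7=C8 and keeps the C6 configuration.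

Step 12
Reactants: 22 allylic alcohol
Product: 24 cis-fused 6β,9β-dihydroxydrim-7-en-11,12-olide 12-(d-menthyl) acetal (C11 α), via dipotassium dienolate 23 (not isolated)
Conditions: 22 added to KN(SiMe3)2 (2.2 equiv), THF, −78 °C; 2-(phenylsulfonyl)-3-phenyloxaziridine, −78 °C; AcOH
Reagents that add atoms: 2-(phenylsulfonyl)-3-phenyloxaziridine, O=S(=O)(c1ccccc1)N1OC1c1ccccc1
Why: Two equivalents of base form the 6-alkoxide and remove the doubly activated C9–H to give the dienolate, which the N-sulfonyloxaziridine hydroxylates at the α-carbon C9 (Davis enolate oxidation); inverse addition prevents the alkoxide from meeting an un-enolised lactone. With C8 trigonal, the face is chosen by the neighbours: the C12 menthyloxy group and the axial C1 methylene on C10 both cover the α-face, so oxygen should arrive on the β-face and C11 move to α. Doing this before acylation avoids vinylogous elimination of a C6 carboxylate from the dienolate.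

Step 13
Reactants: 24 diol; 25 (2E,4E,6E)-octa-2,4,6-trienoic acid
Product: 27 cis-fused 9β-hydroxy-6β-[(2E,4E,6E)-octa-2,4,6-trienoyloxy]drim-7-en-11,12-olide 12-(d-menthyl) acetal, via mixed anhydride 26 (not isolated)
Conditions: 25, 2,4,6-trichlorobenzoyl chloride, Et3N, THF, rt; then 24, DMAP, toluene, rt
Reagents that add atoms: none
Why: Yamaguchi esterification: the mixed anhydride passes the trienoyl group through the acyl-DMAP salt to the secondary allylic 6-OH. The tertiary 9-OH, flanked by the quaternary C10 and the lactone carbonyl, should not compete, and the mild conditions avoid ketene formation or isomerisation of the triene.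

Step 14
Reactants: 27 trienoate acetal
Product: 29 9β-hydroxy-6β-[(2E,4E,6E)-octa-2,4,6-trienoyloxy]-12-oxo-cis-drim-7-en-11-oic acid (target), via hydroxy-lactone 28 (not isolated)
Conditions: CF3CO2H–H2O–THF, 0 °C → rt
Reagents that add atoms: water, O
Why: Acid hydrolysis of the mixed lactone acetal: protonation and loss of menthol give an allyl-stabilised oxocarbenium ion at C12, which water traps to the hydroxy-lactone 28; ring opening gives the C12 enal and the C11 acid of 29. The ester, the triene and the tertiary alcohol should tolerate brief aqueous trifluoroacetic acid, and no stereocenter is affected.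

## Compound list

1 | 2-methoxy-6-methylphenol | COc1cccc(C)c1O | starting material
2 | (5S)-5-[(1S,2R,5S)-2-isopropyl-5-methylcyclohexyloxy]furan-2(5H)-one (d-menthyloxybutenolide) | O=C1C=C[C@@H](O[C@H]2C[C@@H](C)CC[C@@H]2C(C)C)O1 | starting material
3 | 6,6-dimethoxy-2-methylcyclohexa-2,4-dien-1-one (masked o-benzoquinone) | CC1=CC=CC(OC)(OC)C1=O | intermediate
4 | endo adduct: 2,2-dimethoxy-4-methylbicyclo[2.2.2]oct-5-en-3-one with a cis-fused γ-lactone on C7–C8 (C=O carbon on C8, acetal carbon on C7, lactone syn to C5=C6), d-menthyl acetal with S acetal carbon and menthyloxy cis to H-7 | COC1(OC)C(=O)[C@@]2(C)C=C[C@@H]1[C@@H]3[C@@H](O[C@H]4C[C@@H](C)CC[C@@H]4C(C)C)OC(=O)[C@@H]32 | intermediate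
5 | 3-alcohol of 4 (3-OH syn to the C7–C8 bridge) | COC1(OC)[C@H](O)[C@@]2(C)C=C[C@@H]1[C@@H]3[C@@H](O[C@H]4C[C@@H](C)CC[C@@H]4C(C)C)OC(=O)[C@@H]32 | intermediate
6 | 3-methyl ether of 5 (2,2,3-trimethoxy compound) | COC1(OC)[C@H](OC)[C@@]2(C)C=C[C@@H]1[C@@H]3[C@@H](O[C@H]4C[C@@H](C)CC[C@@H]4C(C)C)OC(=O)[C@@H]32 | intermediate
7 | lactone-fused 3-methoxy-4-methylbicyclo[2.2.2]oct-5-en-2-one d-menthyl acetal (3-OMe syn to the C7–C8 bridge) | O=C1[C@H](OC)[C@@]2(C)C=C[C@@H]1[C@@H]3[C@@H](O[C@H]4C[C@@H](C)CC[C@@H]4C(C)C)OC(=O)[C@@H]32 | intermediate
8 | 2-methylprop-1-enylmagnesium bromide | CC(C)=C[Mg]Br | starting material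
9 | (2-methylprop-1-enyl)cerium dichloride | CC(C)=C[Ce](Cl)Cl | intermediate
10 | lactone-fused 3-methoxy-4-methyl-2-(2-methylprop-1-enyl)bicyclo[2.2.2]oct-5-en-2-ol d-menthyl acetal (alkenyl syn to C5=C6; 2-OH and 3-OMe syn to C7–C8) | CC(C)=C[C@@]1(O)[C@H](OC)[C@@]2(C)C=C[C@@H]1[C@@H]3[C@@H](O[C@H]4C[C@@H](C)CC[C@@H]4C(C)C)OC(=O)[C@@H]32 | intermediate
11 | potassium alkoxide of 10 | CC(C)=C[C@@]1([O-])[C@H](OC)[C@@]2(C)C=C[C@@H]1[C@@H]3[C@@H](O[C@H]4C[C@@H](C)CC[C@@H]4C(C)C)OC(=O)[C@@H]32.[K+] | intermediate
12 | potassium C2=C3 enolate of 13 | C1=C[C@@H]3[C@@H](O[C@H]4C[C@@H](C)CC[C@@H]4C(C)C)OC(=O)[C@@H]3[C@@]2(C)[C@@H](OC)C([O-])=CC(C)(C)[C@@H]12.[K+] | intermediate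
13 | cis-fused (5β-H) 1α-methoxy-2-oxodrim-6-en-11,12-olide 12-(d-menthyl) acetal; lactone cis-fused on the β-face (H-8 and H-9 α), 12S | C1=C[C@@H]3[C@@H](O[C@H]4C[C@@H](C)CC[C@@H]4C(C)C)OC(=O)[C@@H]3[C@@]2(C)[C@@H](OC)C(=O)CC(C)(C)[C@@H]12 | intermediate
14 | cis-fused 2-oxodrim-6-en-11,12-olide 12-(d-menthyl) acetal | C1=C[C@@H]3[C@@H](O[C@H]4C[C@@H](C)CC[C@@H]4C(C)C)OC(=O)[C@@H]3[C@@]2(C)CC(=O)CC(C)(C)[C@@H]12 | intermediate
15 | 2-tosylhydrazone of 14 | C1=C[C@@H]3[C@@H](O[C@H]4C[C@@H](C)CC[C@@H]4C(C)C)OC(=O)[C@@H]3[C@@]2(C)CC(=NNS(=O)(=O)c5ccc(C)cc5)CC(C)(C)[C@@H]12 | intermediate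
16 | N-(1,3,2-benzodioxaborol-2-yl)-N'-tosylhydrazine at C2 (either C2 epimer) | C1=C[C@@H]3[C@@H](O[C@H]4C[C@@H](C)CC[C@@H]4C(C)C)OC(=O)[C@@H]3[C@@]2(C)CC(N(NS(=O)(=O)c5ccc(C)cc5)B6Oc7ccccc7O6)CC(C)(C)[C@@H]12 | intermediate
17 | C2 diazene (either C2 epimer) | C1=C[C@@H]3[C@@H](O[C@H]4C[C@@H](C)CC[C@@H]4C(C)C)OC(=O)[C@@H]3[C@@]2(C)CC(N=N)CC(C)(C)[C@@H]12 | intermediate
18 | cis-fused drim-6-en-11,12-olide 12-(d-menthyl) acetal | C1=C[C@@H]3[C@@H](O[C@H]4C[C@@H](C)CC[C@@H]4C(C)C)OC(=O)[C@@H]3[C@@]2(C)CCCC(C)(C)[C@@H]12 | intermediate
19 | cis-fused 6β,7β-epoxydriman-11,12-olide 12-(d-menthyl) acetal | O1[C@@H]2[C@H]1[C@@H]3[C@@H](O[C@H]5C[C@@H](C)CC[C@@H]5C(C)C)OC(=O)[C@@H]3[C@@]4(C)CCCC(C)(C)[C@@H]24 | intermediate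
20 | cis-fused 6β-hydroxy-7α-(phenylseleno)driman-11,12-olide 12-(d-menthyl) acetal | O[C@@H]1[C@@H]([Se]c6ccccc6)[C@@H]3[C@@H](O[C@H]4C[C@@H](C)CC[C@@H]4C(C)C)OC(=O)[C@@H]3[C@@]2(C)CCCC(C)(C)[C@@H]12 | intermediate
21 | Se-oxide of 20 (both configurations at selenium) | O[C@@H]1[C@@H]([Se](=O)c6ccccc6)[C@@H]3[C@@H](O[C@H]4C[C@@H](C)CC[C@@H]4C(C)C)OC(=O)[C@@H]3[C@@]2(C)CCCC(C)(C)[C@@H]12 | intermediate
22 | cis-fused 6β-hydroxydrim-7-en-11,12-olide 12-(d-menthyl) acetal (9α-H, 12S) | O[C@@H]1C=C3[C@@H](O[C@H]4C[C@@H](C)CC[C@@H]4C(C)C)OC(=O)[C@@H]3[C@@]2(C)CCCC(C)(C)[C@@H]12 | intermediate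
23 | dipotassium 6-alkoxide C9=C11 dienolate of 22 | [O-][C@@H]1C=C3[C@@H](O[C@H]4C[C@@H](C)CC[C@@H]4C(C)C)OC([O-])=C3[C@@]2(C)CCCC(C)(C)[C@@H]12.[K+].[K+] | intermediate
24 | cis-fused 6β,9β-dihydroxydrim-7-en-11,12-olide 12-(d-menthyl) acetal (C11 α, 12S) | O[C@@H]1C=C3[C@@H](O[C@H]4C[C@@H](C)CC[C@@H]4C(C)C)OC(=O)[C@@]3(O)[C@@]2(C)CCCC(C)(C)[C@@H]12 | intermediate
25 | (2E,4E,6E)-octa-2,4,6-trienoic acid | C/C=C/C=C/C=C/C(=O)O | starting material
26 | (2E,4E,6E)-octa-2,4,6-trienoic 2,4,6-trichlorobenzoic anhydride | C/C=C/C=C/C=C/C(=O)OC(=O)c1c(Cl)cc(Cl)cc1Cl | intermediate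
27 | cis-fused 9β-hydroxy-6β-[(2E,4E,6E)-octa-2,4,6-trienoyloxy]drim-7-en-11,12-olide 12-(d-menthyl) acetal | C/C=C/C=C/C=C/C(=O)O[C@@H]1C=C3[C@@H](O[C@H]4C[C@@H](C)CC[C@@H]4C(C)C)OC(=O)[C@@]3(O)[C@@]2(C)CCCC(C)(C)[C@@H]12 | intermediate
28 | cis-fused 9β,12-dihydroxy-6β-[(2E,4E,6E)-octa-2,4,6-trienoyloxy]drim-7-en-11,12-olide (both C12 epimers) | C/C=C/C=C/C=C/C(=O)O[C@@H]1C=C3C(O)OC(=O)[C@@]3(O)[C@@]2(C)CCCC(C)(C)[C@@H]12 | intermediate
29 | 9β-hydroxy-6β-[(2E,4E,6E)-octa-2,4,6-trienoyloxy]-12-oxo-cis-drim-7-en-11-oic acid (5β-H, 10β-methyl) | C/C=C/C=C/C=C/C(=O)O[C@@H]1C=C(C=O)[C@@](O)(C(=O)O)[C@@]2(C)CCCC(C)(C)[C@@H]12 | target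

## Step count and risks

Total: 14 steps. Longest linear sequence: 14 steps (1 → 29); 2, 8 and 25 are bought and enter in steps 1, 5 and 13.

**Step 6 (key step).** The most likely failure is a rearrangement too slow to compete with decomposition of the alkoxide (fragmentation, a [1,3] shift or lactone enolate chemistry). The cause is the Z-methyl of the CMe2 terminus, which is forced against the bridgehead methyl in the boat transition state. Fallback: from 7, addition of (E)-prop-1-enyllithium with CeCl3 gives the (E)-propenyl carbinol F1, whose single methyl group points outwards. Rearrangement with KH/18-crown-6 and trapping of the enolate with Me3SiCl gives the silyl enol ether F2. Saegusa–Ito oxidation with Pd(OAc)2 gives the 4-methyl enone F3, and conjugate addition of Me2CuLi installs the second C4 methyl and returns to 13.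

**Step 1.** The cycloaddition may be too slow: the butenolide is only moderately reactive and the diene must form a quaternary bridgehead, so dimerisation of 3, or oxidation of 1 at its free para position, may take over. Fallback: bromination of 1 with Bu4NBr3 gives 4-bromo-2-methoxy-6-methylphenol F4, whose oxidation gives the isolable, non-dimerising bromo dienone F5. Heating with 2 gives the vinyl bromide adduct F6, and Bu3SnH/AIBN removes the bromine to return to 4.

**Step 10.** Poor facial selectivity, or epoxidation on the α-face, is possible because both faces of C6=C7 carry a cis-fused ring. Fallback: from 18, NBS in aqueous THF places the bromonium ion on the face the peracid prefers and water opens it trans to the bromohydrin F7 (or its regioisomer). DBU then closes the epoxide on the opposite face and returns to 19.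

**Step 12.** Oxygen transfer from the bulky oxaziridine to the hindered, aggregated dienolate may be slow, or may occur at C7 or on the α-face; proton return could also give the conjugated butenolide. Fallback: from 22, double silylation (KN(SiMe3)2, Me3SiCl) gives the bis(trimethylsilyl) dienol ether F8. Rubottom oxidation with dimethyldioxirane and acidic desilylation returns to 24.

**Step 14.** Acid strong enough to cleave the acylal may ionise the allylic ester or isomerise the triene. Fallback: from 27, BCl3 at −78 °C exchanges the menthyloxy group for chloride to give the 12-chloro lactone F9. Hydrolysis with aqueous NaHCO3 returns to 28 and hence 29.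

Further compounds
F1 | step 6 | lactone-fused 3-methoxy-4-methyl-2-[(E)-prop-1-enyl]bicyclo[2.2.2]oct-5-en-2-ol d-menthyl acetal | C/C=C/[C@@]1(O)[C@H](OC)[C@@]2(C)C=C[C@@H]1[C@@H]3[C@@H](O[C@H]4C[C@@H](C)CC[C@@H]4C(C)C)OC(=O)[C@@H]32
F2 | step 6 | cis-fused 1α-methoxy-4α-methyl-2-(trimethylsilyloxy)-4-demethyldrima-2,6-dien-11,12-olide 12-(d-menthyl) acetal | C1=C[C@@H]3[C@@H](O[C@H]4C[C@@H](C)CC[C@@H]4C(C)C)OC(=O)[C@@H]3[C@@]2(C)[C@@H](OC)C(O[Si](C)(C)C)=C[C@@H](C)[C@@H]12
F3 | step 6 | cis-fused 1α-methoxy-4-methyl-2-oxo-4-demethyldrima-3,6-dien-11,12-olide 12-(d-menthyl) acetal | C1=C[C@@H]3[C@@H](O[C@H]4C[C@@H](C)CC[C@@H]4C(C)C)OC(=O)[C@@H]3[C@@]2(C)[C@@H](OC)C(=O)C=C(C)[C@@H]12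
F4 | step 1 | 4-bromo-2-methoxy-6-methylphenol | COc1cc(Br)cc(C)c1O
F5 | step 1 | 4-bromo-6,6-dimethoxy-2-methylcyclohexa-2,4-dien-1-one | CC1=CC(Br)=CC(OC)(OC)C1=O
F6 | step 1 | 6-bromo analogue of adduct 4 | COC1(OC)C(=O)[C@@]2(C)C=C(Br)[C@@H]1[C@@H]3[C@@H](O[C@H]4C[C@@H](C)CC[C@@H]4C(C)C)OC(=O)[C@@H]32
F7 | step 10 | cis-fused 6α-bromo-7β-hydroxydriman-11,12-olide 12-(d-menthyl) acetal | Br[C@H]1[C@H](O)[C@@H]3[C@@H](O[C@H]4C[C@@H](C)CC[C@@H]4C(C)C)OC(=O)[C@@H]3[C@@]2(C)CCCC(C)(C)[C@@H]12
F8 | step 12 | 6-O,11-O-bis(trimethylsilyl) dienol ether of 22 | C[Si](C)(C)O[C@@H]1C=C3[C@@H](O[C@H]4C[C@@H](C)CC[C@@H]4C(C)C)OC(O[Si](C)(C)C)=C3[C@@]2(C)CCCC(C)(C)[C@@H]12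
F9 | step 14 | cis-fused 12-chloro-9β-hydroxy-6β-[(2E,4E,6E)-octa-2,4,6-trienoyloxy]drim-7-en-11,12-olide (both C12 epimers) | C/C=C/C=C/C=C/C(=O)O[C@@H]1C=C3C(Cl)OC(=O)[C@@]3(O)[C@@]2(C)CCCC(C)(C)[C@@H]12
A1 | alternative 1 | 2,6-dimethyl-1,4-benzoquinone | CC1=CC(=O)C=C(C)C1=O
A2 | alternative 1 | 4-methylpenta-1,3-diene | C=CC=C(C)C
A3 | alternative 1 | cis-2,5,5,8a-tetramethyl-4a,5,8,8a-tetrahydronaphthalene-1,4-dione | O=C1C=C(C)C(=O)[C@@]2(C)CC=CC(C)(C)[C@@H]12
A4 | alternative 2 | (2Z,8Z,10E)-9-(tert-butyldimethylsilyloxy)-12-(4-methoxybenzyloxy)-3,7,7-trimethyldodeca-2,8,10-trienal | O=C/C=C(C)\CCCC(C)(C)/C=C(\O[Si](C)(C)C(C)(C)C)/C=C/COCc1ccc(OC)cc1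
A5 | alternative 2 | cis-fused 4-(tert-butyldimethylsilyloxy)-2-[(4-methoxybenzyloxy)methyl]-5,5,8a-trimethyl-1,2,4a,5,6,7,8,8a-octahydronaphthalene-1-carbaldehyde | CC(C)(C)[Si](C)(C)OC1=C[C@@H](COCc3ccc(OC)cc3)[C@@H](C=O)[C@@]2(C)CCCC(C)(C)[C@@H]12
A6 | alternative 3 | cis-fused 3-(tert-butyldimethylsilyloxy)-4,4,7a-trimethyloctahydro-1H-inden-1-one | CC(C)(C)[Si](C)(C)O[C@@H]1CC(=O)[C@@]2(C)CCCC(C)(C)[C@@H]12
A7 | alternative 3 | ethyl diazoacetate | CCOC(=O)C=[N+]=[N-]
A8 | alternative 3 | ethyl 4-(tert-butyldimethylsilyloxy)-1-hydroxy-5,5,8a-trimethyl-3,4,4a,5,6,7,8,8a-octahydronaphthalene-2-carboxylate (cis-fused, enol form) | CC(C)(C)[Si](C)(C)O[C@@H]1CC(C(=O)OCC)=C(O)[C@@]2(C)CCCC(C)(C)[C@@H]12
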